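**Retrosynthetic overview**
- The (E)-enol ester is made last by C–O coupling of an (E)-alkenyl iodide with 3-methylbut-2-enoic acid; the iodide comes from an (E)-alkenylsilane carried through the route.
- The 2-(hydroxymethyl)enone comes from a Morita–Baylis–Hillman reaction on a cycloheptenone made by regioselective ketone dehydrogenation; the acetonyl group is carried as a 2-methoxyallyl group.
- C6 and C7 come from a ligand-controlled conjugate alkenylation of an (S)-4,4-disubstituted cyclohept-2-enone, followed by enolate alkylation anti to the new group.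
- The seven-membered ring comes from a one-carbon radical ring expansion (siloxycyclopropane, FeCl3) of a six-membered silyl enol ether, which puts the enone next to the quaternary centre. The six-membered ring is bought; the seven-membered ring is the only ring formed.
- The quaternary centre comes from a copper-catalysed asymmetric conjugate addition of the alkylzirconocene from 2-methylpent-4-en-2-ol to 3-methylcyclohex-2-en-1-one.

Assumption: the target is taken exactly as the given SMILES, (5S,6S,7S) with an (E)-enol ester; in the two ligand-controlled steps the ligand antipode that gives the drawn configuration is used (sense confirmed on small scale), and 3-bromo-2-methoxyprop-1-ene is bought.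

**Step 1**
Reactants: 1 2-methylpent-4-en-2-ol; 2 3-methylcyclohex-2-en-1-one
Product: 5 (S)-trimethyl[(3-methyl-3-{4-methyl-4-[(trimethylsilyl)oxy]pentyl}cyclohex-1-en-1-yl)oxy]silane, via silyl ether 3 (not isolated), via alkylzirconocene 4 (not isolated)
Conditions: HMDS, Me3SiOTf (1 mol %), neat, rt, evaporate; Cp2Zr(H)Cl, CH2Cl2, rt; CuCl (10 mol %), AgNTf2 (11 mol %), BINOL/bis(1-phenylethyl)amine phosphoramidite (11 mol %), 2, Me3SiCl, Et2O, rt; Et3N, pentane, filtration
Reagents that add atoms: hexamethyldisilazane C[Si](C)(C)N[Si](C)(C)C; chlorotrimethylsilane C[Si](C)(C)Cl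
Why: Hydrozirconation followed by copper-catalysed asymmetric conjugate addition of the primary alkylzirconocene to the β-methyl enone, in which the chiral phosphoramidite–copper complex selects one enone face and so sets the (S) quaternary centre, while Me3SiCl traps the regiodefined enolate as the silyl enol ether on the side of the quaternary carbon that cannot be made from the ketone.

**Step 2**
Reactants: 5 (S)-trimethyl[(3-methyl-3-{4-methyl-4-[(trimethylsilyl)oxy]pentyl}cyclohex-1-en-1-yl)oxy]silane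
Product: 6 (5S)-5-methyl-5-{4-methyl-4-[(trimethylsilyl)oxy]pentyl}-1-[(trimethylsilyl)oxy]bicyclo[4.1.0]heptane (both ring-fusion diastereomers)
Conditions: Et2Zn, CH2I2, CH2Cl2, 0 °C to rt
Reagents that add atoms: diiodomethane ICI
Why: Furukawa–Simmons–Smith cyclopropanation of the electron-rich silyl enol ether; the two new ring-fusion centres need no control because both are destroyed in step 3.

**Step 3**
Reactants: 6 (5S)-5-methyl-5-{4-methyl-4-[(trimethylsilyl)oxy]pentyl}-1-[(trimethylsilyl)oxy]bicyclo[4.1.0]heptane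
Product: 8 (S)-4-(4-hydroxy-4-methylpentyl)-4-methylcyclohept-2-en-1-one, via chloro ketone 7 (not isolated)
Conditions: FeCl3, DMF, 0 °C to rt; 1 M HCl work-up; NaOAc, MeOH, reflux
Reagents that add atoms: none
Why: Ito–Saegusa one-carbon ring expansion, in which FeCl3 oxidises the siloxycyclopropane to an alkoxy radical whose β-scission breaks the internal bond, the ring-enlarged β-keto radical is chlorinated and NaOAc eliminates HCl (E1cB), giving the cycloheptenone with its β-carbon next to the untouched quaternary centre (the acid work-up also frees the tertiary alcohol).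

**Step 4**
Reactants: 8 (S)-4-(4-hydroxy-4-methylpentyl)-4-methylcyclohept-2-en-1-one; 9 (E)-(2-bromoethenyl)trimethylsilane; 10 3-bromo-2-methoxyprop-1-ene
Product: 13 (2S,3R,4S)-4-(4-hydroxy-4-methylpentyl)-2-(2-methoxyprop-2-en-1-yl)-4-methyl-3-[(E)-2-(trimethylsilyl)ethenyl]cycloheptan-1-one, via alkenylalane 11 (not isolated), via aluminium enolate 12 (not isolated)
Conditions: 9, t-BuLi (2 equiv), Et2O, −78 °C, then Me2AlCl; 8 + Me3Al (1 equiv), copper thiophene-2-carboxylate (5 mol %), chiral phosphinamine of the SimplePhos type (5.5 mol %), Et2O/THF, −30 °C; MeLi, then 10, DMPU, −30 to 0 °C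
Reagents that add atoms: none
Why: Copper-catalysed asymmetric conjugate addition of an alkenylalane followed by alkylation of the aluminate enolate (tandem conjugate addition–enolate alkylation), in which the chiral copper complex, not the nearly unbiased quaternary centre, puts the alkenyl group on the face cis to the methyl group and the allylic bromide then enters anti to it, giving the 2,3-trans ketone and diverting the minor enantiomer of 8 into a separable diastereomer.

**Step 5**
Reactants: 13 (2S,3R,4S)-4-(4-hydroxy-4-methylpentyl)-2-(2-methoxyprop-2-en-1-yl)-4-methyl-3-[(E)-2-(trimethylsilyl)ethenyl]cycloheptan-1-one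
Product: 14 (5S,6R,7S)-5-(4-hydroxy-4-methylpentyl)-7-(2-methoxyprop-2-en-1-yl)-5-methyl-6-[(E)-2-(trimethylsilyl)ethenyl]cyclohept-2-en-1-one
Conditions: Zn(TMP)2 (1.5 equiv), diethyl allyl phosphate (1.0 equiv), [Pd(allyl)Cl]2 (2.5 mol %), toluene, 120 °C; NH4Cl work-up
Reagents that add atoms: none
Why: Allyl-palladium-catalysed α,β-dehydrogenation of the zinc enolate formed by kinetic deprotonation at the unhindered ring CH2 (β-hydride elimination from the palladium enolate), which leaves the hindered α-CH, the enol ether, the vinylsilane and all three stereocentres untouched.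

**Step 6**
Reactants: 14 (5S,6R,7S)-5-(4-hydroxy-4-methylpentyl)-7-(2-methoxyprop-2-en-1-yl)-5-methyl-6-[(E)-2-(trimethylsilyl)ethenyl]cyclohept-2-en-1-one
Product: 16 (5S,6R,7S)-2-(hydroxymethyl)-5-(4-hydroxy-4-methylpentyl)-5-methyl-7-(2-oxopropyl)-6-[(E)-2-(trimethylsilyl)ethenyl]cyclohept-2-en-1-one, via enol ether alcohol 15 (not isolated)
Conditions: 37% aq. CH2O, imidazole, 1 M NaHCO3, THF, rt; then 0.5 M HCl, THF, 0 °C
Reagents that add atoms: formaldehyde C=O; water O
Why: Morita–Baylis–Hillman hydroxymethylation (imidazole adds to the unhindered enone β-carbon, the enolate adds to formaldehyde, imidazole is eliminated) run while the acetonyl ketone is still masked, followed by mild acid hydrolysis of the methyl enol ether to the methyl ketone; no stereocentre is touched.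

**Step 7**
Reactants: 16 (5S,6R,7S)-2-(hydroxymethyl)-5-(4-hydroxy-4-methylpentyl)-5-methyl-7-(2-oxopropyl)-6-[(E)-2-(trimethylsilyl)ethenyl]cyclohept-2-en-1-one
Product: 17 (5S,6R,7S)-2-(hydroxymethyl)-5-(4-hydroxy-4-methylpentyl)-6-[(E)-2-iodoethenyl]-5-methyl-7-(2-oxopropyl)cyclohept-2-en-1-one
Conditions: NIS, 1,1,1,3,3,3-hexafluoropropan-2-ol, 0 °C, 10 min
Reagents that add atoms: N-iodosuccinimide O=C1CCC(=O)N1I
Why: Electrophilic ipso-iododesilylation of the vinylsilane through a β-silyl cation, which in the fluorinated alcohol goes with retention of the E geometry and spares the electron-poor enone and the free alcohols.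

**Step 8**
Reactants: 17 (5S,6R,7S)-2-(hydroxymethyl)-5-(4-hydroxy-4-methylpentyl)-6-[(E)-2-iodoethenyl]-5-methyl-7-(2-oxopropyl)cyclohept-2-en-1-one; 18 3-methylbut-2-enoic acid
Product: 19 (5S,6S,7S)-2-(hydroxymethyl)-5-(4-hydroxy-4-methylpentyl)-5-methyl-6-[(E)-2-(3-methylbut-2-enoyloxy)ethenyl]-7-(2-oxopropyl)cyclohept-2-en-1-one (CNP0359016.1)
Conditions: 18 (2 equiv), Cs2CO3 (1 equiv), CuI (10 mol %), 3,4,7,8-tetramethyl-1,10-phenanthroline (20 mol %), 4 Å MS, toluene, 70 °C
Reagents that add atoms: none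
Why: Proposed new method: intermolecular copper-catalysed C(sp2)–O coupling of an unactivated (E)-alkenyl iodide with a caesium carboxylate, forming the enol ester C–O bond with retention of the E geometry: the phenanthroline-bound monovalent copper carboxylate inserts into the C–I bond with retention to give a trivalent alkenylcopper carboxylate that reductively eliminates the ester, while the weakly basic carboxylate leaves both free alcohols and the three stereocentres untouched; the closest known reaction types are the Ullmann–Goldberg vinylation of alcohols and amides by alkenyl iodides, the intramolecular copper-catalysed O-vinylation of carboxylic acids to enol lactones and the oxidative copper-catalysed coupling of alkenyltrifluoroborates with carboxylic acids.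

**Compound list**
1 | 2-methylpent-4-en-2-ol | C=CCC(C)(C)O | starting material
2 | 3-methylcyclohex-2-en-1-one | CC1=CC(=O)CCC1 | starting material
3 | trimethyl[(2-methylpent-4-en-2-yl)oxy]silane | C=CCC(C)(C)O[Si](C)(C)C | intermediate
4 | chlorobis(cyclopentadienyl){4-methyl-4-[(trimethylsilyl)oxy]pentyl}zirconium | C[Si](C)(C)OC(C)(C)CCC[Zr](Cl)(C1C=CC=C1)C1C=CC=C1 | intermediate
5 | (S)-trimethyl[(3-methyl-3-{4-methyl-4-[(trimethylsilyl)oxy]pentyl}cyclohex-1-en-1-yl)oxy]silane | C[Si](C)(C)OC1=C[C@@](C)(CCCC(C)(C)O[Si](C)(C)C)CCC1 | intermediate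
6 | (5S)-5-methyl-5-{4-methyl-4-[(trimethylsilyl)oxy]pentyl}-1-[(trimethylsilyl)oxy]bicyclo[4.1.0]heptane, both ring-fusion diastereomers | C[Si](C)(C)OC12CC1[C@@](C)(CCCC(C)(C)O[Si](C)(C)C)CCC2 | intermediate
7 | (4S)-3-chloro-4-(4-hydroxy-4-methylpentyl)-4-methylcycloheptan-1-one, both C3 epimers | O=C1CC(Cl)[C@@](C)(CCCC(C)(C)O)CCC1 | intermediate
8 | (S)-4-(4-hydroxy-4-methylpentyl)-4-methylcyclohept-2-en-1-one | O=C1CCC[C@](C)(CCCC(C)(C)O)C=C1 | intermediate
9 | (E)-(2-bromoethenyl)trimethylsilane | C[Si](C)(C)/C=C/Br | starting material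
10 | 3-bromo-2-methoxyprop-1-ene | COC(=C)CBr | starting material
11 | dimethyl[(E)-2-(trimethylsilyl)ethenyl]alane | C[Si](C)(C)/C=C/[Al](C)C | intermediate
12 | dimethylaluminium (3R,4S)-4-{4-[(dimethylalumanyl)oxy]-4-methylpentyl}-4-methyl-3-[(E)-2-(trimethylsilyl)ethenyl]cyclohept-1-en-1-olate | C1=C(O[Al](C)C)CCC[C@](C)(CCCC(C)(C)O[Al](C)C)[C@H]1/C=C/[Si](C)(C)C | intermediate
13 | (2S,3R,4S)-4-(4-hydroxy-4-methylpentyl)-2-(2-methoxyprop-2-en-1-yl)-4-methyl-3-[(E)-2-(trimethylsilyl)ethenyl]cycloheptan-1-one | COC(=C)C[C@@H]1C(=O)CCC[C@](C)(CCCC(C)(C)O)[C@H]1/C=C/[Si](C)(C)C | intermediate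
14 | (5S,6R,7S)-5-(4-hydroxy-4-methylpentyl)-7-(2-methoxyprop-2-en-1-yl)-5-methyl-6-[(E)-2-(trimethylsilyl)ethenyl]cyclohept-2-en-1-one | COC(=C)C[C@@H]1C(=O)C=CC[C@](C)(CCCC(C)(C)O)[C@H]1/C=C/[Si](C)(C)C | intermediate
15 | (5S,6R,7S)-2-(hydroxymethyl)-5-(4-hydroxy-4-methylpentyl)-7-(2-methoxyprop-2-en-1-yl)-5-methyl-6-[(E)-2-(trimethylsilyl)ethenyl]cyclohept-2-en-1-one | COC(=C)C[C@@H]1C(=O)C(CO)=CC[C@](C)(CCCC(C)(C)O)[C@H]1/C=C/[Si](C)(C)C | intermediate
16 | (5S,6R,7S)-2-(hydroxymethyl)-5-(4-hydroxy-4-methylpentyl)-5-methyl-7-(2-oxopropyl)-6-[(E)-2-(trimethylsilyl)ethenyl]cyclohept-2-en-1-one | CC(=O)C[C@@H]1C(=O)C(CO)=CC[C@](C)(CCCC(C)(C)O)[C@H]1/C=C/[Si](C)(C)C | intermediate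
17 | (5S,6R,7S)-2-(hydroxymethyl)-5-(4-hydroxy-4-methylpentyl)-6-[(E)-2-iodoethenyl]-5-methyl-7-(2-oxopropyl)cyclohept-2-en-1-one | CC(=O)C[C@@H]1C(=O)C(CO)=CC[C@](C)(CCCC(C)(C)O)[C@H]1/C=C/I | intermediate
18 | 3-methylbut-2-enoic acid | CC(C)=CC(=O)O | starting material
19 | (5S,6S,7S)-2-(hydroxymethyl)-5-(4-hydroxy-4-methylpentyl)-5-methyl-6-[(E)-2-(3-methylbut-2-enoyloxy)ethenyl]-7-(2-oxopropyl)cyclohept-2-en-1-one (CNP0359016.1) | CC(=O)C[C@@H]1C(=O)C(CO)=CC[C@](C)(CCCC(C)(C)O)[C@H]1/C=C/OC(=O)C=C(C)C | target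

**Step count and risk**
Total steps: 8. Longest linear sequence: 8 (from 1 or 2 to 19). No protecting-group step is needed: the tertiary alcohol is silylated in the flask in step 1 and freed in step 3.

The three steps most likely to fail, with fallbacks:

Step 4 (ligand-controlled alkenylation and enolate alkylation on a hindered enone in one flask). The fallback separates the two bond formations and sets out from 8. Ethynyltrimethylsilane and Cp2Zr(H)Cl give chlorobis(cyclopentadienyl)[(E)-2-(trimethylsilyl)ethenyl]zirconium F1. F1 is added to 8 under [Rh(cod)(MeCN)2]BF4/BINAP catalysis (ligand antipode chosen as before, protic work-up) to give (3R,4S)-4-(4-hydroxy-4-methylpentyl)-4-methyl-3-[(E)-2-(trimethylsilyl)ethenyl]cycloheptan-1-one F2. Allyl-palladium dehydrogenation of its zinc enolate (Zn(TMP)2, [Pd(allyl)Cl]2, diethyl allyl phosphate; deprotonation at the CH2 remote from the substituted carbons, regioisomer removed by chromatography) gives (5S,6R)-5-(4-hydroxy-4-methylpentyl)-5-methyl-6-[(E)-2-(trimethylsilyl)ethenyl]cyclohept-2-en-1-one F3. The cross-conjugated lithium enolate of F3 (LDA, THF, −78 °C) is alkylated by 10 anti to the alkenyl group, and the fallback comes back to the route at 14.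

Step 6 (Baylis–Hillman reaction on a slow seven-membered enone). The fallback replaces the organocatalytic C–C bond formation by a cross-coupling and sets out from 14. Dilute HCl gives (5S,6R,7S)-5-(4-hydroxy-4-methylpentyl)-5-methyl-7-(2-oxopropyl)-6-[(E)-2-(trimethylsilyl)ethenyl]cyclohept-2-en-1-one F4. α-Iodination (I2, pyridine, CH2Cl2) gives (5S,6R,7S)-5-(4-hydroxy-4-methylpentyl)-2-iodo-5-methyl-7-(2-oxopropyl)-6-[(E)-2-(trimethylsilyl)ethenyl]cyclohept-2-en-1-one F5. Stille coupling with Bu3SnCH2OH (Pd(PPh3)4, dioxane, 80 °C) comes back to the route at 16.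

Step 8 (the proposed new coupling). The fallback uses known chemistry through boron and sets out from 17. Miyaura borylation (B2pin2, PdCl2(PPh3)2, KOPh, toluene, 50 °C) gives (5S,6S,7S)-2-(hydroxymethyl)-5-(4-hydroxy-4-methylpentyl)-5-methyl-7-(2-oxopropyl)-6-[(E)-2-(4,4,5,5-tetramethyl-1,3,2-dioxaborolan-2-yl)ethenyl]cyclohept-2-en-1-one F6. KHF2 in aqueous MeOH gives the corresponding potassium (E)-alkenyltrifluoroborate, (5S,6S,7S), with BF3K in place of the pinacol boronate F7. The known oxidative copper-catalysed coupling of the alkenyltrifluoroborate with 18 (CuBr, DMAP, 4 Å MS, O2, 60 °C) goes with retention and comes back to the route at 19.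

**Further compounds**
F1 | step 4 | chlorobis(cyclopentadienyl)[(E)-2-(trimethylsilyl)ethenyl]zirconium | C[Si](C)(C)/C=C/[Zr](Cl)(C1C=CC=C1)C1C=CC=C1
F2 | step 4 | (3R,4S)-4-(4-hydroxy-4-methylpentyl)-4-methyl-3-[(E)-2-(trimethylsilyl)ethenyl]cycloheptan-1-one | C1C(=O)CCC[C@](C)(CCCC(C)(C)O)[C@H]1/C=C/[Si](C)(C)C
F3 | step 4 | (5S,6R)-5-(4-hydroxy-4-methylpentyl)-5-methyl-6-[(E)-2-(trimethylsilyl)ethenyl]cyclohept-2-en-1-one | C1C(=O)C=CC[C@](C)(CCCC(C)(C)O)[C@H]1/C=C/[Si](C)(C)C
F4 | step 6 | (5S,6R,7S)-5-(4-hydroxy-4-methylpentyl)-5-methyl-7-(2-oxopropyl)-6-[(E)-2-(trimethylsilyl)ethenyl]cyclohept-2-en-1-one | CC(=O)C[C@@H]1C(=O)C=CC[C@](C)(CCCC(C)(C)O)[C@H]1/C=C/[Si](C)(C)C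
F5 | step 6 | (5S,6R,7S)-5-(4-hydroxy-4-methylpentyl)-2-iodo-5-methyl-7-(2-oxopropyl)-6-[(E)-2-(trimethylsilyl)ethenyl]cyclohept-2-en-1-one | CC(=O)C[C@@H]1C(=O)C(I)=CC[C@](C)(CCCC(C)(C)O)[C@H]1/C=C/[Si](C)(C)C
F6 | step 8 | (5S,6S,7S)-2-(hydroxymethyl)-5-(4-hydroxy-4-methylpentyl)-5-methyl-7-(2-oxopropyl)-6-[(E)-2-(4,4,5,5-tetramethyl-1,3,2-dioxaborolan-2-yl)ethenyl]cyclohept-2-en-1-one | CC(=O)C[C@@H]1C(=O)C(CO)=CC[C@](C)(CCCC(C)(C)O)[C@H]1/C=C/B1OC(C)(C)C(C)(C)O1
F7 | step 8 | potassium (E)-alkenyltrifluoroborate of F6, (5S,6S,7S), BF3K in place of the pinacol boronate | CC(=O)C[C@@H]1C(=O)C(CO)=CC[C@](C)(CCCC(C)(C)O)[C@H]1/C=C/[B-](F)(F)F.[K+]
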